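The catalyst is conserved: in this closed flask at constant volume its forms, free or bound, add up to the charge of 0.095 mol% on the starting material.

all flasks: starting material 0.050 M; free catalyst 0.095 mol%

| flask | reagent | capture agent | remark | time |
|---|---|---|---|---|
| grey | 0.80 equiv | 0.015 M | the very flask that is asked about, followed so far |  |
| flask | 0.800 equiv | 0.0150 M |  | 12 h |

grey run (percent of the starting material charged): time / h: target / % = 0.833: 6.9; 2.50: 11.7; 4.00: 12.0; 6.00: 12.4; 10.0: 11.6; 12.0: 11.6

(scatter of a reading: 0.3 percentage points)

- target, in percent of the starting material first charged, at 12 h
- the option that brings most further target ("none" if no option brings more than 2 percentage points) (noon / midnight / dawn / dusk / none)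
- target present, with what was taken out counted in, in percent of the starting material first charged, after midnight
- target present, with what was taken out counted in, in percent of the starting material first charged, after dusk

- noon: at 12 h add free catalyst, 100 % of the amount charged, then wait 25 h
- midnight: change nothing and wait 25 h more
- dawn: at 12 h add reagent, 50.0 % of the amount charged, then wait 25 h
- dusk: at 12 h take out 90 % of the target then present, then wait 25 h

- target taken out counts as made
- additions bring no volume worth counting

I built the grey flask up one process at a time. The main step by itself, starting material and reagent to target with a catalyst that keeps turning over, runs on towards the limit set by the limiting reagent at 0.800 equiv. The readings instead went flat by 4.00 h, and the four from then on average 11.9 %. So I added capture of the catalyst as the second process. The capture agent stands at 316 times the catalyst, so I treated the loss as pseudo-first-order, with the rate of making target decaying exponentially. The first reading against the plateau gave a lifetime τ of 0.961 h, far shorter than the 12 h in question. One run also fits an equilibrium near the plateau, but I judged capture likelier. The end state is then a count: the turnover capacity N, target made per catalyst charged before capture ends the work, read here as 125. Last I looked for a slow drain of target: the final reading lies 0.8 percentage points below the highest, but both readings carry a scatter of 0.3 points, so I counted no drain. By my own count I therefore expected 11.9 % now, and N times the added catalyst, 12 points, of fresh target from noon, with no new turnovers from the other options. The forecast gave 11.9 % now, 11.9 % after midnight, 12 % after dusk and noon as best, with a figure of its own for noon that differs from my count: "Fresh catalyst gives another burst of about +9–10 points".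

The flask gave 11.4 % now, 7.45 % after midnight, 11.0 % after dusk and noon as best. Measured from now, noon ended at 5.4 points and midnight at −3.9 points, a gap of 9.3 points for the added catalyst, beside the 12 points that N promised.

    catalyst intermediate B → free catalyst + target (k = 20000 h⁻¹)
    target + free catalyst ⇌ isomer of the product + free catalyst, rate k2*[free catalyst]*[target] forward; the back reaction follows from the equilibrium constant (K = 0.622, k = 8580 L mol⁻¹ h⁻¹)
    starting material + catalyst intermediate A ⇌ catalyst intermediate B (K = 9.41 L mol⁻¹, k = 18400 L mol⁻¹ h⁻¹)
    reagent + target → over-reaction product (k = 0.577 L mol⁻¹ h⁻¹)
    catalyst intermediate B + capture agent → trapped intermediate (k = 7680 L mol⁻¹ h⁻¹)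
    reagent + free catalyst → catalyst intermediate A (k = 4290 L mol⁻¹ h⁻¹)

In the neighbouring flask, with 0.24 mol% of catalyst, N gives 30.1 %; that flask held 25.9 % of target at 12 h, together with 12.3 % of isomer of the product and 3.37 % of over-reaction product.

The readings are simulated with constants of no real substance; noise was put on by code.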